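**Strategy.** The flavone is cut at O1–C8a. Ring A's C6–C7–C8 triad (OMe, O, OMe) is a syringyl unit whose two flanking carbons, C5 and C8a, are equivalent and both oxygenated; a 2,6-dibromosyringoyl group therefore serves as ring A. The precursor is a 2-methoxy-1,3-diketone carrying this dibromoaryl group on one carbonyl and the benzyl-protected 2-methoxy-4,5-dioxyphenyl ring B on the other. One copper-catalysed enolate O-arylation closes ring C at either bromide and leaves the second bromide at C5, peri to the carbonyl, ready for hydroxylation; hydrogenolysis then frees the three benzyl-protected phenols.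

Key step: step 9

Remark on the chemistry: the target has no stereocentre, so no enantiocontrol is needed. The only stereocentre on the route, C2 of diketone 15, is racemic and is erased in step 9.

**Step 1**
Reactants: 1 3,4-bis(benzyloxy)benzaldehyde
Product: 3 3,4-bis(benzyloxy)phenol, via aryl formate 2 (not isolated)
Conditions: mCPBA, CH2Cl2, 0 °C to rt; then K2CO3 (cat.), MeOH, rt
Reagents that add atoms: mCPBA, O=C(OO)c1cccc(Cl)c1
Why: Baeyer–Villiger (Dakin-type) oxidation in which the electron-rich aryl group migrates to give the formate, which mild methanolysis cleaves to the phenol while the benzyl ethers stay untouched.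

**Step 2**
Reactants: 3 3,4-bis(benzyloxy)phenol
Product: 4 1,2-bis(benzyloxy)-4-methoxybenzene
Conditions: MeI, K2CO3, acetone, reflux
Reagents that add atoms: iodomethane, CI
Why: Williamson ether synthesis on the only free phenol.

**Step 3**
Reactants: 4 1,2-bis(benzyloxy)-4-methoxybenzene
Product: 5 1,2-bis(benzyloxy)-4-bromo-5-methoxybenzene
Conditions: NBS (1.0 equiv), MeCN, 0 °C to rt
Reagents that add atoms: N-bromosuccinimide, O=C1CCC(=O)N1Br
Why: Electrophilic aromatic bromination should go to the position ortho to OMe and para to a benzyloxy group, the most activated and least hindered site of a 1,2,4-trialkoxybenzene.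

**Step 4**
Reactants: 6 methoxyacetyl chloride
Product: 7 N,2-dimethoxy-N-methylacetamide
Conditions: MeNH(OMe)·HCl, Et3N, CH2Cl2, 0 °C to rt
Reagents that add atoms: N,O-dimethylhydroxylamine hydrochloride, CNOC.Cl
Why: N-acylation of the hydroxylamine by the acid chloride gives the Weinreb amide.

**Step 5**
Reactants: 5 1,2-bis(benzyloxy)-4-bromo-5-methoxybenzene; 7 N,2-dimethoxy-N-methylacetamide
Product: 9 1-[4,5-bis(benzyloxy)-2-methoxyphenyl]-2-methoxyethan-1-one, via aryllithium 8 (not isolated)
Conditions: n-BuLi, THF, −78 °C; then 7, −78 to 0 °C; aq. NH4Cl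
Reagents that add atoms: n-butyllithium, [Li]CCCC (lithium of intermediate 8 only)
Why: Bromine–lithium exchange at −78 °C outruns benzylic deprotonation, and the Weinreb ketone synthesis stops at the ketone because the chelated tetrahedral adduct survives until the quench.

**Step 6**
Reactants: 10 methyl syringate
Product: 12 4-(benzyloxy)-3,5-dimethoxybenzoic acid, via methyl ester 11 (not isolated)
Conditions: BnBr, K2CO3, DMF, 60 °C; then 2 M NaOH, MeOH, 60 °C; HCl to pH 2
Reagents that add atoms: benzyl bromide, BrCc1ccccc1; sodium hydroxide, [Na+].[OH-]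
Why: Williamson O-benzylation followed by saponification, done before bromination because the ester still has free ortho positions and hydrolyses readily, which a 2,6-dibromobenzoate would not.

**Step 7**
Reactants: 12 4-(benzyloxy)-3,5-dimethoxybenzoic acid
Product: 13 4-(benzyloxy)-2,6-dibromo-3,5-dimethoxybenzoic acid
Conditions: Br2 (2.2 equiv), NaOAc, AcOH, rt to 40 °C, dark
Reagents that add atoms: bromine, BrBr
Why: Electrophilic aromatic dibromination at the two equivalent free positions, each ortho to one methoxy and para to the other, as known for 3,4,5-trialkoxybenzoic acids; acetate removes HBr to spare the benzyl ether, and C1 is meta to both methoxy groups so ipso attack should not compete.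

**Step 8**
Reactants: 13 4-(benzyloxy)-2,6-dibromo-3,5-dimethoxybenzoic acid; 9 1-[4,5-bis(benzyloxy)-2-methoxyphenyl]-2-methoxyethan-1-one
Product: 15 1-[4-(benzyloxy)-2,6-dibromo-3,5-dimethoxyphenyl]-3-[4,5-bis(benzyloxy)-2-methoxyphenyl]-2-methoxypropane-1,3-dione (racemic), via acid chloride 14 (not isolated)
Conditions: (COCl)2, DMF (cat.), CH2Cl2, rt, evaporate; then 9, MgBr2·OEt2, i-Pr2NEt, CH2Cl2, 0 °C to rt
Reagents that add atoms: oxalyl chloride, O=C(Cl)C(=O)Cl (chlorine of intermediate 14 only)
Why: Claisen-type C-acylation of a magnesium enolate made by soft enolisation, in which chelation by the α-methoxy group and formation of the magnesium diketonate should favour C- over O-acylation, while the di-ortho-substituted aroyl chloride reacts through acylium-like activation by MgBr2.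

**Step 9**
Reactants: 15 1-[4-(benzyloxy)-2,6-dibromo-3,5-dimethoxyphenyl]-3-[4,5-bis(benzyloxy)-2-methoxyphenyl]-2-methoxypropane-1,3-dione
Product: 16 7-(benzyloxy)-2-[4,5-bis(benzyloxy)-2-methoxyphenyl]-5-bromo-3,6,8-trimethoxy-4H-chromen-4-one
Conditions: CuI (10 mol %), 1,10-phenanthroline (20 mol %), K2CO3 (2 equiv), dry DMF, 90 °C, Ar
Reagents that add atoms: none
Why: K2CO3 converts 15 into its diketonate, which binds Cu(I)–phenanthroline; oxidative addition into the neighbouring ortho C–Br bond and C–O reductive elimination join the enolate oxygen of the ring-B carbonyl to the aryl carbon and create O1–C8a. This is the Ullmann-type intramolecular O-arylation of 1-(2-haloaryl)-1,3-diketones, a known flavone synthesis. Ring C forms as a six-membered ring by attack of oxygen on the arene carbon with the C–Br bond exocyclic (6-exo type closure at an sp2 carbon); C-arylation is excluded because it would give a four-membered ring. No stereocentre is created, and the racemic C2 centre of 15 becomes the sp2 carbon C3. The step needs closure onto ring A only, once only, and at no preferred bromide: only ring A carries halogen, the two bromides are equivalent by the local symmetry of the syringoyl ring, and under anhydrous conditions no nucleophile remains for the C5 bromide after closure.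

**Step 10**
Reactants: 16 7-(benzyloxy)-2-[4,5-bis(benzyloxy)-2-methoxyphenyl]-5-bromo-3,6,8-trimethoxy-4H-chromen-4-one
Product: 17 7-(benzyloxy)-2-[4,5-bis(benzyloxy)-2-methoxyphenyl]-5-hydroxy-3,6,8-trimethoxy-4H-chromen-4-one
Conditions: Cu(acac)2 (5 mol %), N,N'-bis(4-hydroxy-2,6-dimethylphenyl)oxalamide (5 mol %), LiOH·H2O (2.2 equiv), DMSO/H2O 4:1, 80 °C, Ar; aq. HCl work-up
Reagents that add atoms: lithium hydroxide monohydrate, O.[Li+].[OH-]
Why: Ullmann-type copper-catalysed hydroxylation of an aryl bromide, helped here by the peri C4 carbonyl, which should direct copper to the C5–Br bond; benzyl and methyl ethers are inert to these conditions.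

**Step 11**
Reactants: 17 7-(benzyloxy)-2-[4,5-bis(benzyloxy)-2-methoxyphenyl]-5-hydroxy-3,6,8-trimethoxy-4H-chromen-4-one
Product: 18 5,7,4',5'-tetrahydroxy-3,6,8,2'-tetramethoxyflavone (target, achiral)
Conditions: H2 (1 atm), 10% Pd/C, EtOAc/MeOH 1:1, rt; filtration and concentration under Ar
Reagents that add atoms: none
Why: Catalytic hydrogenolysis should cleave the three benzyl ethers without touching the methyl ethers or the fully substituted, conjugated C2=C3 bond; no halogen is left to be reduced.

**Compound list**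

1 | 3,4-bis(benzyloxy)benzaldehyde | O=Cc1ccc(OCc2ccccc2)c(OCc2ccccc2)c1 | starting material
2 | 3,4-bis(benzyloxy)phenyl formate | O=COc1ccc(OCc2ccccc2)c(OCc2ccccc2)c1 | intermediate (not isolated)
3 | 3,4-bis(benzyloxy)phenol | Oc1ccc(OCc2ccccc2)c(OCc2ccccc2)c1 | intermediate
4 | 1,2-bis(benzyloxy)-4-methoxybenzene | COc1ccc(OCc2ccccc2)c(OCc2ccccc2)c1 | intermediate
5 | 1,2-bis(benzyloxy)-4-bromo-5-methoxybenzene | COc1cc(OCc2ccccc2)c(OCc2ccccc2)cc1Br | intermediate
6 | methoxyacetyl chloride | COCC(=O)Cl | starting material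
7 | N,2-dimethoxy-N-methylacetamide | COCC(=O)N(C)OC | intermediate
8 | [4,5-bis(benzyloxy)-2-methoxyphenyl]lithium | COc1cc(OCc2ccccc2)c(OCc2ccccc2)cc1[Li] | intermediate (not isolated)
9 | 1-[4,5-bis(benzyloxy)-2-methoxyphenyl]-2-methoxyethan-1-one | COCC(=O)c1cc(OCc2ccccc2)c(OCc2ccccc2)cc1OC | intermediate
10 | methyl syringate (methyl 4-hydroxy-3,5-dimethoxybenzoate) | COC(=O)c1cc(OC)c(O)c(OC)c1 | starting material
11 | methyl 4-(benzyloxy)-3,5-dimethoxybenzoate | COC(=O)c1cc(OC)c(OCc2ccccc2)c(OC)c1 | intermediate (not isolated)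
12 | 4-(benzyloxy)-3,5-dimethoxybenzoic acid | OC(=O)c1cc(OC)c(OCc2ccccc2)c(OC)c1 | intermediate
13 | 4-(benzyloxy)-2,6-dibromo-3,5-dimethoxybenzoic acid | OC(=O)c1c(Br)c(OC)c(OCc2ccccc2)c(OC)c1Br | intermediate
14 | 4-(benzyloxy)-2,6-dibromo-3,5-dimethoxybenzoyl chloride | O=C(Cl)c1c(Br)c(OC)c(OCc2ccccc2)c(OC)c1Br | intermediate (not isolated)
15 | 1-[4-(benzyloxy)-2,6-dibromo-3,5-dimethoxyphenyl]-3-[4,5-bis(benzyloxy)-2-methoxyphenyl]-2-methoxypropane-1,3-dione (racemic, enolisable) | COc1cc(OCc2ccccc2)c(OCc2ccccc2)cc1C(=O)C(OC)C(=O)c1c(Br)c(OC)c(OCc2ccccc2)c(OC)c1Br | intermediate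
16 | 7-(benzyloxy)-2-[4,5-bis(benzyloxy)-2-methoxyphenyl]-5-bromo-3,6,8-trimethoxy-4H-chromen-4-one | COc1cc(OCc2ccccc2)c(OCc2ccccc2)cc1-c1oc2c(OC)c(OCc3ccccc3)c(OC)c(Br)c2c(=O)c1OC | intermediate
17 | 7-(benzyloxy)-2-[4,5-bis(benzyloxy)-2-methoxyphenyl]-5-hydroxy-3,6,8-trimethoxy-4H-chromen-4-one | COc1cc(OCc2ccccc2)c(OCc2ccccc2)cc1-c1oc2c(OC)c(OCc3ccccc3)c(OC)c(O)c2c(=O)c1OC | intermediate
18 | 5,7,4',5'-tetrahydroxy-3,6,8,2'-tetramethoxyflavone (no stereocentre) | COc1cc(O)c(O)cc1-c1oc2c(OC)c(O)c(OC)c(O)c2c(=O)c1OC | target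

**Step count.** 11 steps in total. The longest linear sequence is 8 steps (1, 2, 3, 5, 8, 9, 10, 11, from 3,4-bis(benzyloxy)benzaldehyde); the ring A branch (steps 6, 7) and the Weinreb amide (step 4) join at steps 8 and 5.

**Steps most likely to fail**

Step 9 (key step). Oxidative addition at the doubly ortho-substituted, out-of-plane aroyl bromide may be slow, so that base-induced retro-Claisen cleavage of the 2-methoxy-1,3-diketone or protodebromination takes over. The fallback changes the leaving group and not the catalyst recipe. It sets out from acid 12: NIS (2.3 equiv) with catalytic TFA in MeCN should give 4-(benzyloxy)-2,6-diiodo-3,5-dimethoxybenzoic acid F1. Oxalyl chloride with catalytic DMF gives 4-(benzyloxy)-2,6-diiodo-3,5-dimethoxybenzoyl chloride F2, which acylates the magnesium enolate of 9 as in step 8 to give 1-[4-(benzyloxy)-2,6-diiodo-3,5-dimethoxyphenyl]-3-[4,5-bis(benzyloxy)-2-methoxyphenyl]-2-methoxypropane-1,3-dione F3. The aryl iodide should undergo the copper O-arylation near 40 °C with K2CO3, where the diketone is stable, giving 7-(benzyloxy)-2-[4,5-bis(benzyloxy)-2-methoxyphenyl]-5-iodo-3,6,8-trimethoxy-4H-chromen-4-one F4. F4 is hydroxylated under the conditions of step 10, and the fallback comes back to the route at 17.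

Step 10. Hydroxide may add at C2 and open the pyranone ring, with retro-Claisen loss of ring B, and the 5-hydroxy-4-keto chelate of the product may sequester copper and stall turnover. The fallback avoids hydroxide and a free peri phenol. It sets out from 16: palladium-catalysed C–O coupling with benzyl alcohol (RockPhos Pd G3, Cs2CO3, toluene, 90 °C) should give 5,7-bis(benzyloxy)-2-[4,5-bis(benzyloxy)-2-methoxyphenyl]-3,6,8-trimethoxy-4H-chromen-4-one F5. Its four benzyl ethers are removed under the conditions of step 11, so the fallback comes back to the route at the target 18.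

Step 8. The di-ortho-brominated aroyl chloride may react sluggishly at carbon, leading to O-acylation to an enol ester or to recovered ketone. The fallback replaces the acylation by aldol addition and oxidation. It sets out from acid chloride 14 and ketone 9: LiAlH(O-t-Bu)3 in THF at −78 °C should reduce 14 to 4-(benzyloxy)-2,6-dibromo-3,5-dimethoxybenzaldehyde F6. The lithium enolate of 9 (LiHMDS, THF, −78 °C) adds to F6 to give 3-[4-(benzyloxy)-2,6-dibromo-3,5-dimethoxyphenyl]-1-[4,5-bis(benzyloxy)-2-methoxyphenyl]-3-hydroxy-2-methoxypropan-1-one F7 as a mixture of diastereomers, whose two stereocentres are destroyed later. Dess–Martin periodinane (NaHCO3, CH2Cl2) oxidises the carbinol, and the fallback comes back to the route at diketone 15.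

**Further compounds**

F1 | step 9 | 4-(benzyloxy)-2,6-diiodo-3,5-dimethoxybenzoic acid | OC(=O)c1c(I)c(OC)c(OCc2ccccc2)c(OC)c1I
F2 | step 9 | 4-(benzyloxy)-2,6-diiodo-3,5-dimethoxybenzoyl chloride | O=C(Cl)c1c(I)c(OC)c(OCc2ccccc2)c(OC)c1I
F3 | step 9 | 1-[4-(benzyloxy)-2,6-diiodo-3,5-dimethoxyphenyl]-3-[4,5-bis(benzyloxy)-2-methoxyphenyl]-2-methoxypropane-1,3-dione (racemic) | COc1cc(OCc2ccccc2)c(OCc2ccccc2)cc1C(=O)C(OC)C(=O)c1c(I)c(OC)c(OCc2ccccc2)c(OC)c1I
F4 | step 9 | 7-(benzyloxy)-2-[4,5-bis(benzyloxy)-2-methoxyphenyl]-5-iodo-3,6,8-trimethoxy-4H-chromen-4-one | COc1cc(OCc2ccccc2)c(OCc2ccccc2)cc1-c1oc2c(OC)c(OCc3ccccc3)c(OC)c(I)c2c(=O)c1OC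
F5 | step 10 | 5,7-bis(benzyloxy)-2-[4,5-bis(benzyloxy)-2-methoxyphenyl]-3,6,8-trimethoxy-4H-chromen-4-one | COc1cc(OCc2ccccc2)c(OCc2ccccc2)cc1-c1oc2c(OC)c(OCc3ccccc3)c(OC)c(OCc3ccccc3)c2c(=O)c1OC
F6 | step 8 | 4-(benzyloxy)-2,6-dibromo-3,5-dimethoxybenzaldehyde | O=Cc1c(Br)c(OC)c(OCc2ccccc2)c(OC)c1Br
F7 | step 8 | 3-[4-(benzyloxy)-2,6-dibromo-3,5-dimethoxyphenyl]-1-[4,5-bis(benzyloxy)-2-methoxyphenyl]-3-hydroxy-2-methoxypropan-1-one (racemic mixture of diastereomers) | COc1cc(OCc2ccccc2)c(OCc2ccccc2)cc1C(=O)C(OC)C(O)c1c(Br)c(OC)c(OCc2ccccc2)c(OC)c1Br
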